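Assumption: only substrates, building blocks, intermediates and products are numbered; reagents are named in the steps, with SMILES where they add atoms.

## Retrosynthetic overview

1. Target 24 ⇐ keto-lactone 20: the C(CH3)=CH unit comes from a ketone by enol triflate formation and Negishi methylation, then desilylation.
2. 20 ⇐ intermolecular Michael addition of the kinetic lithium dienolate of (R)-cryptone 17 to O-TBS-(+)-altholactone 12, followed in the same flask by intramolecular Michael closure.
3. 12 ⇐ (+)-altholactone 11 ⇐ Z-Wittig/lactonisation of the 2,5-anhydro aldehyde 9; its oxolane comes from a benzylic-mesylate ring switch and its phenyl from a chelation-controlled Grignard addition, starting from diacetone-D-glucose 1.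
4. 17 ⇐ organocatalytic Michael addition of isovaleraldehyde 13 to methyl vinyl ketone 14, then aldol condensation.
5. Ring order: oxolane → pyranone; separately the cyclohexenone; finally the bicyclo[2.2.2]octane.

## Route

Step 1
Reactants: 1 1,2:5,6-di-O-isopropylidene-α-D-glucofuranose
Product: 2 3-O-benzyl-1,2:5,6-di-O-isopropylidene-α-D-glucofuranose
Conditions: NaH, BnBr, TBAI (cat.), THF, 0 °C → rt
Reagents that add atoms: benzyl bromide, BrCc1ccccc1
Why: Williamson etherification of the only free hydroxyl; no stereocentre is touched.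

Step 2
Reactants: 2 3-O-benzyl-1,2:5,6-di-O-isopropylidene-α-D-glucofuranose
Product: 4 3-O-benzyl-1,2-O-isopropylidene-α-D-xylo-pentodialdo-1,4-furanose, via 5,6-diol 3 (not isolated)
Conditions: H5IO6 (1.3 equiv), EtOAc, rt
Reagents that add atoms: none
Why: Periodic acid hydrolyses the more labile terminal 5,6-acetonide and then performs Malaprade glycol cleavage of the freed diol, leaving the cis-fused 1,2-acetonide and the ring stereocentres intact.

Step 3
Reactants: 4 3-O-benzyl-1,2-O-isopropylidene-α-D-xylo-pentodialdo-1,4-furanose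
Product: 5 (5S)-3-O-benzyl-1,2-O-isopropylidene-5-C-phenyl-α-D-xylofuranose (L-ido-type benzylic alcohol)
Conditions: PhMgBr, THF, −78 → 0 °C; aq NH4Cl
Reagents that add atoms: phenylmagnesium bromide, Br[Mg]c1ccccc1
Why: Chelation-controlled Grignard addition (Mg bridging the aldehyde O and ring O-4) delivers phenyl to the face anti to C-3, giving the 5S alcohol as the major isomer; the minor 5R epimer is removed by chromatography.

Step 4
Reactants: 5 (5S)-3-O-benzyl-1,2-O-isopropylidene-5-C-phenyl-α-D-xylofuranose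
Product: 6 (5S)-3-O-benzyl-1,2-O-isopropylidene-5-O-methanesulfonyl-5-C-phenyl-α-D-xylofuranose
Conditions: MsCl, Et3N, CH2Cl2, 0 °C
Reagents that add atoms: methanesulfonyl chloride, CS(=O)(=O)Cl
Why: O-sulfonylation with retention; the neighbouring C–O bonds inductively retard ionisation, so the benzylic mesylate can be handled.

Step 5
Reactants: 6 (5S)-3-O-benzyl-1,2-O-isopropylidene-5-O-methanesulfonyl-5-C-phenyl-α-D-xylofuranose
Product: 7 (5R)-2,5-anhydro-3-O-benzyl-5-C-phenyl-D-xylose dimethyl acetal (oxolane with Ph and CH(OMe)2 cis; free OH trans to Ph; OBn cis to CH(OMe)2)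
Conditions: 2% HCl in MeOH (from AcCl), reflux
Reagents that add atoms: methanol, CO
Why: Acid-catalysed transacetalisation opens the furanose to the dimethyl acetal, whose free 2-OH displaces the benzylic mesylate in a 5-exo-tet SN2 ring switch with inversion (5S → 5R), forming the oxolane.

Step 6
Reactants: 7 (5R)-2,5-anhydro-3-O-benzyl-5-C-phenyl-D-xylose dimethyl acetal
Product: 8 (5R)-2,5-anhydro-5-C-phenyl-D-xylose dimethyl acetal (3,4-diol)
Conditions: H2 (1 atm), 10% Pd/C, EtOAc–MeOH, rt
Reagents that add atoms: none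
Why: Catalytic hydrogenolysis cleaves the primary O-benzyl ether much faster than the cyclic secondary 2-phenyloxolane C–O bond (as in C-aryl glycoside debenzylations); no stereocentre changes.

Step 7
Reactants: 8 (5R)-2,5-anhydro-5-C-phenyl-D-xylose dimethyl acetal
Product: 9 (5R)-2,5-anhydro-5-C-phenyl-D-xylose (free aldehyde; used crude)
Conditions: TFA–H2O (9:1), 0 °C → rt
Reagents that add atoms: water, O
Why: Acid-catalysed acetal hydrolysis; the α-alkoxy aldehyde is not exposed to base, so C-2 does not epimerise.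

Step 8
Reactants: 9 (5R)-2,5-anhydro-5-C-phenyl-D-xylose
Product: 11 (+)-altholactone [(2R,3R,3aS,7aS)-3-hydroxy-2-phenyl-2,3,3a,7a-tetrahydro-5H-furo[3,2-b]pyran-5-one], via Z-enoate 10 (not isolated)
Conditions: Ph3P=CHCO2Me, MeOH, 0 °C → rt
Reagents that add atoms: methyl (triphenylphosphoranylidene)acetate, COC(=O)C=P(c1ccccc1)(c1ccccc1)c1ccccc1
Why: Wittig olefination of an α-alkoxy aldehyde with a stabilised ylide in methanol is Z-selective, and the Z-ester sits next to the cis hydroxyl and lactonises to the cis-fused pyranone; the minor E-ester cannot cyclise and is separated.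

Step 9
Reactants: 11 (+)-altholactone
Product: 12 3-O-(tert-butyldimethylsilyl)-(+)-altholactone
Conditions: TBSOTf, 2,6-lutidine, CH2Cl2, −78 → 0 °C
Reagents that add atoms: tert-butyldimethylsilyl trifluoromethanesulfonate, CC(C)(C)[Si](C)(C)OS(=O)(=O)C(F)(F)F
Why: Silylation of the secondary alcohol with a non-nucleophilic base removes the only acidic proton before the enolate step and does not touch the enoate.

Step 10
Reactants: 13 isovaleraldehyde (3-methylbutanal); 14 methyl vinyl ketone
Product: 15 (R)-2-isopropyl-5-oxohexanal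
Conditions: (R)-2-(methoxydiphenylmethyl)pyrrolidine (5 mol %), ethyl 3,4-dihydroxybenzoate (20 mol %), neat, 4 °C
Reagents that add atoms: none
Why: Enamine-catalysed asymmetric Michael addition in which the (R)-prolinol ether shields one face of the E-enamine, so the enone is attacked from the open face and C-2 is set as R.

Step 11
Reactants: 15 (R)-2-isopropyl-5-oxohexanal
Product: 17 (R)-4-isopropylcyclohex-2-en-1-one [(R)-cryptone], via aldol 16 (not isolated)
Conditions: LiOH (0.1 equiv), iPrOH, rt
Reagents that add atoms: none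
Why: Intramolecular aldol condensation (methyl-ketone enolate onto the aldehyde, then E1cB dehydration) is faster than α-epimerisation of the aldehyde, so the stereocentre is carried into C-4 of the enone.

Step 12
Reactants: 17 (R)-cryptone; 12 3-O-(tert-butyldimethylsilyl)-(+)-altholactone
Product: 20 O-TBS keto-lactone (bicyclo[2.2.2]octan-2-one double-Michael adduct; skeleton and configuration of 24 with C=O/CH2 in place of C(CH3)=CH), via lithium dienolate 18 (not isolated), via Michael-adduct enolate 19 (not isolated)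
Conditions: LDA (1.15 equiv), 17 (1.2 equiv), THF, −78 °C; then 12 (1.0 equiv), −78 → 0 °C; aq NH4Cl
Reagents that add atoms: none
Why: Michael–Michael annulation in which the α′-carbon of the cross-conjugated dienolate adds to the lactone β-carbon anti to the cis-fused oxolane oxygen and the resulting lactone enolate closes onto the enone β-carbon anti to the isopropyl group, a combination that with these two enantiomers can only give the endo, cis-fused adduct with the target configuration at all four new centres and with unambiguous regiochemistry.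

Step 13
Reactants: 20 O-TBS keto-lactone
Product: 22 O-TBS enol triflate (OTf on the alkene carbon that later carries CH3), via potassium enolate 21 (not isolated)
Conditions: KHMDS (1.05 equiv), THF, −78 °C; PhNTf2, −78 → 0 °C
Reagents that add atoms: N-phenylbis(trifluoromethanesulfonimide), O=S(=O)(N(c1ccccc1)S(=O)(=O)C(F)(F)F)C(F)(F)F
Why: Enolate O-triflation; the ketone is far more acidic than the lactone and can enolise only toward its CH2 because the other α-carbon is a bridgehead (Bredt), so a single regioisomer forms.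

Step 14
Reactants: 22 O-TBS enol triflate
Product: 23 O-TBS ether of the target
Conditions: MeZnCl (2 equiv), Pd(PPh3)4 (5 mol %), THF, 50 °C
Reagents that add atoms: methylzinc chloride, C[Zn]Cl
Why: Negishi cross-coupling (oxidative addition into the alkenyl triflate, transmetalation, reductive elimination) installs the vinylic methyl without touching the lactone, the silyl ether or any stereocentre.

Step 15
Reactants: 23 O-TBS ether of the target
Product: 24 target CNP0249919.1
Conditions: HF·pyridine, THF, 0 °C → rt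
Reagents that add atoms: none
Why: Fluoride-mediated desilylation under buffered acidic conditions leaves the δ-lactone and the trisubstituted alkene intact and changes no stereocentre.

## Compound list

1 | 1,2:5,6-di-O-isopropylidene-α-D-glucofuranose (diacetone-D-glucose) | CC1(C)OC[C@@H](O1)[C@H]1O[C@@H]2OC(C)(C)O[C@@H]2[C@H]1O | starting material
2 | 3-O-benzyl-1,2:5,6-di-O-isopropylidene-α-D-glucofuranose | CC1(C)OC[C@@H](O1)[C@H]1O[C@@H]2OC(C)(C)O[C@@H]2[C@H]1OCc1ccccc1 | intermediate
3 | 3-O-benzyl-1,2-O-isopropylidene-α-D-glucofuranose (5,6-diol, not isolated) | OC[C@@H](O)[C@H]1O[C@@H]2OC(C)(C)O[C@@H]2[C@H]1OCc1ccccc1 | intermediate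
4 | 3-O-benzyl-1,2-O-isopropylidene-α-D-xylo-pentodialdo-1,4-furanose | O=C[C@H]1O[C@@H]2OC(C)(C)O[C@@H]2[C@H]1OCc1ccccc1 | intermediate
5 | (5S)-3-O-benzyl-1,2-O-isopropylidene-5-C-phenyl-α-D-xylofuranose | O[C@@H](c1ccccc1)[C@H]1O[C@@H]2OC(C)(C)O[C@@H]2[C@H]1OCc1ccccc1 | intermediate
6 | (5S)-3-O-benzyl-1,2-O-isopropylidene-5-O-mesyl-5-C-phenyl-α-D-xylofuranose | CS(=O)(=O)O[C@@H](c1ccccc1)[C@H]1O[C@@H]2OC(C)(C)O[C@@H]2[C@H]1OCc1ccccc1 | intermediate
7 | (5R)-2,5-anhydro-3-O-benzyl-5-C-phenyl-D-xylose dimethyl acetal | COC(OC)[C@@H]1O[C@H](c2ccccc2)[C@@H](O)[C@@H]1OCc1ccccc1 | intermediate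
8 | (5R)-2,5-anhydro-5-C-phenyl-D-xylose dimethyl acetal | COC(OC)[C@@H]1O[C@H](c2ccccc2)[C@@H](O)[C@@H]1O | intermediate
9 | (5R)-2,5-anhydro-5-C-phenyl-D-xylose (aldehyde) | O=C[C@@H]1O[C@H](c2ccccc2)[C@@H](O)[C@@H]1O | intermediate
10 | methyl (Z)-3-[3,4-dihydroxy-5-phenyloxolan-2-yl]prop-2-enoate, Z-enoate of 9 (not isolated) | COC(=O)/C=C\[C@@H]1O[C@H](c2ccccc2)[C@@H](O)[C@@H]1O | intermediate
11 | (+)-altholactone, (2R,3R,3aS,7aS)-3-hydroxy-2-phenyl-2,3,3a,7a-tetrahydro-5H-furo[3,2-b]pyran-5-one | O=C1O[C@H]2[C@H](O)[C@@H](c3ccccc3)O[C@H]2C=C1 | intermediate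
12 | 3-O-(tert-butyldimethylsilyl)-(+)-altholactone | O=C1O[C@H]2[C@H](O[Si](C)(C)C(C)(C)C)[C@@H](c3ccccc3)O[C@H]2C=C1 | intermediate
13 | isovaleraldehyde | CC(C)CC=O | starting material
14 | methyl vinyl ketone | CC(=O)C=C | starting material
15 | (R)-2-isopropyl-5-oxohexanal | CC(C)[C@H](C=O)CCC(C)=O | intermediate
16 | (4R)-3-hydroxy-4-isopropylcyclohexan-1-one (aldol, carbinol epimers, not isolated) | CC(C)[C@H]1CCC(=O)CC1O | intermediate
17 | (R)-4-isopropylcyclohex-2-en-1-one, (R)-cryptone | CC(C)[C@H]1CCC(=O)C=C1 | intermediate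
18 | lithium (4R)-4-isopropylcyclohexa-1,5-dien-1-olate (not isolated) | CC(C)[C@H]1CC=C(O[Li])C=C1 | intermediate
19 | lithium lactone enolate of the mono-Michael adduct, cryptone C-6 bonded to lactone C-7 (not isolated) | O=C1C=C[C@@H](C(C)C)C[C@@H]1[C@@H]2C=C(O[Li])O[C@H]3[C@H](O[Si](C)(C)C(C)(C)C)[C@@H](c4ccccc4)O[C@@H]23 | intermediate
20 | O-TBS keto-lactone (bicyclo[2.2.2]octan-2-one) | O=C1C[C@@H]2[C@@H]3C(=O)O[C@H]4[C@H](O[Si](C)(C)C(C)(C)C)[C@@H](c5ccccc5)O[C@H]4[C@@H]3[C@H]1C[C@@H]2C(C)C | intermediate
21 | potassium enolate of 20 (not isolated) | [K]OC1=C[C@@H]2[C@@H]3C(=O)O[C@H]4[C@H](O[Si](C)(C)C(C)(C)C)[C@@H](c5ccccc5)O[C@H]4[C@@H]3[C@H]1C[C@@H]2C(C)C | intermediate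
22 | O-TBS enol triflate | O=S(=O)(OC1=C[C@@H]2[C@@H]3C(=O)O[C@H]4[C@H](O[Si](C)(C)C(C)(C)C)[C@@H](c5ccccc5)O[C@H]4[C@@H]3[C@H]1C[C@@H]2C(C)C)C(F)(F)F | intermediate
23 | O-TBS ether of the target | CC1=C[C@@H]2[C@@H]3C(=O)O[C@H]4[C@H](O[Si](C)(C)C(C)(C)C)[C@@H](c5ccccc5)O[C@H]4[C@@H]3[C@H]1C[C@@H]2C(C)C | intermediate
24 | CNP0249919.1 | CC1=C[C@@H]2[C@@H]3C(=O)O[C@H]4[C@H](O)[C@@H](c5ccccc5)O[C@H]4[C@@H]3[C@H]1C[C@@H]2C(C)C | target

## Summary and risks

Total step count: 15.
Longest linear sequence: 13 steps (steps 1–9, then 12–15); the cryptone branch (steps 10–11) joins at step 12.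

The three steps most likely to fail:

Step 12 (Michael–Michael annulation). The first Michael addition may stall at the mono-adduct, or the lactone may be deprotonated at its γ-position instead. The fallback sets out from 17 (with 12) and comes back at 20. Cryptone 17 is converted with LDA/TMSCl (THF, −78 °C) into (5R)-5-isopropyl-2-(trimethylsilyloxy)cyclohexa-1,3-diene F1. This neutral diene is combined with 12 in a thermal or Me2AlCl-promoted Diels–Alder cycloaddition (toluene, 110 °C), which should show the same para regiochemistry and the same anti/anti/endo selectivity, to give the silyl enol ether cycloadduct F2. Brief treatment with 1 M HCl in THF at 0 °C cleaves only the enol silyl ether and gives 20.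

Step 5 (mesylate ring switch). Partial ionisation of the benzylic mesylate or methanolysis would erode the C-5 configuration or the yield. The fallback sets out from 6 and comes back at 7, and separates ring opening from ring closure. Mesylate 6 is opened with EtSH/TFA (0 °C) to the open-chain (5S)-3-O-benzyl-5-O-mesyl-5-C-phenyl-D-xylose diethyl dithioacetal F3. Under non-alkoxide buffered conditions (2,6-lutidine, MeCN, 60 °C) the free 2-OH of F3 closes onto C-5 with inversion to give the 2,5-anhydro diethyl dithioacetal F4. Transacetalisation of F4 with I2/NaHCO3 in MeOH delivers dimethyl acetal 7.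

Step 13 (enol triflate). Competing deprotonation of the lactone, or retro-Michael opening of the ketone enolate, would lower the yield. The fallback sets out from 20 and comes back at 23, and avoids any strong base. Ketone 20 is condensed with 1,2-bis(tert-butyldimethylsilyl)hydrazine (Sc(OTf)3 cat.) to the N-TBS hydrazone F5. Barton-type iodination of F5 (I2, tetramethylguanidine, THF, 0 °C) gives the alkenyl iodide F6, with the double bond again forced away from the bridgehead. F6 undergoes the same Pd(PPh3)4/MeZnCl coupling to give 23.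

## Further compounds

F1 | step 12 | (5R)-5-isopropyl-2-(trimethylsilyloxy)cyclohexa-1,3-diene | CC(C)[C@H]1CC=C(O[Si](C)(C)C)C=C1
F2 | step 12 | trimethylsilyl enol ether Diels–Alder adduct of F1 and 12 | C[Si](C)(C)OC1=C[C@@H]2[C@@H]3C(=O)O[C@H]4[C@H](O[Si](C)(C)C(C)(C)C)[C@@H](c5ccccc5)O[C@H]4[C@@H]3[C@H]1C[C@@H]2C(C)C
F3 | step 5 | (5S)-3-O-benzyl-5-O-mesyl-5-C-phenyl-D-xylose diethyl dithioacetal | CCSC(SCC)[C@H](O)[C@@H](OCc1ccccc1)[C@H](O)[C@@H](OS(C)(=O)=O)c1ccccc1
F4 | step 5 | (5R)-2,5-anhydro-3-O-benzyl-5-C-phenyl-D-xylose diethyl dithioacetal | CCSC(SCC)[C@@H]1O[C@H](c2ccccc2)[C@@H](O)[C@@H]1OCc1ccccc1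
F5 | step 13 | N-(tert-butyldimethylsilyl)hydrazone of 20 | CC(C)(C)[Si](C)(C)NN=C1C[C@@H]2[C@@H]3C(=O)O[C@H]4[C@H](O[Si](C)(C)C(C)(C)C)[C@@H](c5ccccc5)O[C@H]4[C@@H]3[C@H]1C[C@@H]2C(C)C
F6 | step 13 | O-TBS alkenyl iodide (I in place of OTf of 22) | IC1=C[C@@H]2[C@@H]3C(=O)O[C@H]4[C@H](O[Si](C)(C)C(C)(C)C)[C@@H](c5ccccc5)O[C@H]4[C@@H]3[C@H]1C[C@@H]2C(C)C
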